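**Plan**

1. Retrosynthetic cuts: first the four O–benzyl bonds and the helper OH at C2. Then the pyran ring of the isoflavan is cut at O1–C2 and C3–C4 in one operation. The resulting o-hydroxybenzhydrol is cut at C4–C4a, then C6''–CHO and C6''–I lead back to (2S)-naringenin. The C2–C3 unit goes back by a one-carbon homologation to 2,6-dimethoxyphenol.
2. Enabling feature: C4 is benzylic to ring A, sits ortho to the ring oxygen (O1–C8a=C4a–C4) and also carries the electron-rich C6'' of the flavanone. O1=C8a–C4a=C4 can therefore be unmasked as an o-quinone methide heterodiene. C2–C3 is brought in as an arylacetaldehyde; the aldehyde oxidation level at C2 is the activating helper.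
3. Forward order: the flavanone rings come ready-made with naringenin (steps 1–4: benzylation, iodination at C6'', formylation, ortho-hydroxyalkylation of the ring-A phenol). Steps 5–8 make the arylacetaldehyde. Step 9 closes the only ring formed in the synthesis (C3–C4, then O1–C2). Step 10 removes the helper OH and step 11 the benzyl ethers.
4. Stereochemistry: C2'' comes from the chiral pool. C3 comes from the shielded face of the catalyst-bound enamine. C4 comes from the endo approach that places the two aryl groups trans, giving (3R,4S).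

Key step: step 9

Assumption: (2S)-naringenin of high enantiomeric purity is taken as a commercial starting material. Unprimed locants refer to the isoflavan ring system, single primes to its 3-aryl group and double primes to the flavanone unit.

**Route**

Step 1
Reactants: 1 (2S)-naringenin
Product: 2 (2S)-7-(benzyloxy)-2-[4-(benzyloxy)phenyl]-5-hydroxychroman-4-one
Conditions: BnOH (2.2 equiv), PPh3, DIAD, THF, 0 °C to rt
Reagents that add atoms: benzyl alcohol, OCc1ccccc1
Why: Mitsunobu etherification should alkylate only the two acidic, non-chelated phenols, leave the hydrogen-bonded 5-OH free and, being free of base, avoid the retro-oxa-Michael ring opening that would racemize C2.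

Step 2
Reactants: 2 (2S)-7-(benzyloxy)-2-[4-(benzyloxy)phenyl]-5-hydroxychroman-4-one
Product: 3 (2S)-7-(benzyloxy)-2-[4-(benzyloxy)phenyl]-5-hydroxy-6-iodochroman-4-one
Conditions: BnMe3N[ICl2] (1.05 equiv), CaCO3, CH2Cl2–MeOH, rt
Reagents that add atoms: benzyltrimethylammonium dichloroiodate, C[N+](C)(C)Cc1ccccc1.Cl[I-]Cl
Why: Electrophilic aromatic iodination of a 5-hydroxy-7-alkoxy chromanone ring should go ortho to the free chelated phenol, to C6 and not C8, as is known for this reagent with 5-hydroxy-7-alkoxyflavones, while CaCO3 takes up the HCl.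

Step 3
Reactants: 3 (2S)-7-(benzyloxy)-2-[4-(benzyloxy)phenyl]-5-hydroxy-6-iodochroman-4-one
Product: 4 (2S)-7-(benzyloxy)-2-[4-(benzyloxy)phenyl]-5-hydroxy-4-oxochromane-6-carbaldehyde
Conditions: Pd(PPh3)4 (5 mol%), CO (3 atm), Bu3SnH (slow addition), toluene, 50 °C
Reagents that add atoms: carbon monoxide, [C-]#[O+]
Why: Palladium-catalysed reductive carbonylation of the aryl iodide (oxidative addition, CO insertion, hydride transfer from tin to the acylpalladium) should give the aldehyde under neutral conditions that leave the flavanone and its C2 centre alone.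

Step 4
Reactants: 4 (2S)-7-(benzyloxy)-2-[4-(benzyloxy)phenyl]-5-hydroxy-4-oxochromane-6-carbaldehyde; 5 3-(benzyloxy)phenol; 6 phenylboronic acid
Product: 8 (2S)-7-(benzyloxy)-6-{[4-(benzyloxy)-2-hydroxyphenyl](hydroxy)methyl}-2-[4-(benzyloxy)phenyl]-5-hydroxychroman-4-one (both carbinol epimers), via benzodioxaborin 7 (not isolated)
Conditions: EtCO2H (0.3 equiv), 4 Å MS, toluene, 90 °C; then propane-1,3-diol, THF, rt; product used without storage
Reagents that add atoms: none
Why: Boronic-acid-templated ortho-specific hydroxyalkylation of a phenol should deliver the aldehyde carbon to the free ortho position para to the benzyloxy group, the cyclic boronate 7 holds back a second arylation, and transesterification with the diol frees the o-hydroxybenzhydrol, whose uncontrolled carbinol centre is erased in step 9.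

Step 5
Reactants: 9 2,6-dimethoxyphenol
Product: 10 2-(benzyloxy)-1,3-dimethoxybenzene
Conditions: BnBr, K2CO3, DMF, rt
Reagents that add atoms: benzyl bromide, BrCc1ccccc1
Why: Williamson etherification of the phenoxide should protect the future 3'-OH as a benzyl ether that falls in the final hydrogenolysis.

Step 6
Reactants: 10 2-(benzyloxy)-1,3-dimethoxybenzene
Product: 11 3-(benzyloxy)-2,4-dimethoxybenzaldehyde
Conditions: POCl3, DMF, 0 to 80 °C; then ice-water
Reagents that add atoms: N,N-dimethylformamide, CN(C)C=O; water, O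
Why: Vilsmeier–Haack formylation should enter at C4, ortho to one methoxy group and para to the other, because the twisted central benzyloxy group is the weakest director of the 1,2,3-trioxygenated ring.

Step 7
Reactants: 11 3-(benzyloxy)-2,4-dimethoxybenzaldehyde
Product: 12 2-(benzyloxy)-1,3-dimethoxy-4-(2-methoxyethenyl)benzene (E/Z mixture)
Conditions: Ph3P(CH2OMe)Cl, KOtBu, THF, 0 °C to rt
Reagents that add atoms: (methoxymethyl)triphenylphosphonium chloride, COC[P+](c1ccccc1)(c1ccccc1)c1ccccc1.[Cl-]
Why: Wittig olefination with the methoxymethylene ylide should add the one carbon that becomes C2, and the alkene geometry does not matter because the next step removes it.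

Step 8
Reactants: 12 2-(benzyloxy)-1,3-dimethoxy-4-(2-methoxyethenyl)benzene
Product: 13 [3-(benzyloxy)-2,4-dimethoxyphenyl]acetaldehyde
Conditions: HCO2H, CH2Cl2–H2O, rt; used at once
Reagents that add atoms: water, O
Why: Acid hydrolysis of the enol ether (C-protonation, addition of water, loss of methanol) should free the arylacetaldehyde, which is used directly because it self-condenses on standing.

Step 9
Reactants: 8 (2S)-7-(benzyloxy)-6-{[4-(benzyloxy)-2-hydroxyphenyl](hydroxy)methyl}-2-[4-(benzyloxy)phenyl]-5-hydroxychroman-4-one; 13 [3-(benzyloxy)-2,4-dimethoxyphenyl]acetaldehyde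
Product: 15 (2S)-7-(benzyloxy)-6-{(3R,4S)-7-(benzyloxy)-3-[3-(benzyloxy)-2,4-dimethoxyphenyl]-2-hydroxychroman-4-yl}-2-[4-(benzyloxy)phenyl]-5-hydroxychroman-4-one (anomeric mixture at C2), via o-quinone methide 14 (not isolated)
Conditions: (R)-α,α-diphenylprolinol trimethylsilyl ether (20 mol%), (PhO)2P(O)OH (30 mol%), CHCl3, 0 °C to rt, 13 (2 equiv) added slowly
Reagents that add atoms: none
Why: Acid-promoted dehydration of 8 should unmask o-quinone methide 14 (heterodiene O1=C8a–C4a=C4); the (E)-enamine formed from 13 and the secondary amine adds with its α-carbon to C4 (C3–C4 bond), and the ring-A phenoxide then closes onto the iminium carbon (O1–C2 bond), hydrolysis giving the lactol and returning the amine. The closest known reaction type is the aminocatalytic formal [4+2] reaction (Michael addition then hemiacetalization) of aldehydes with o-quinone methides generated in situ, which gives trans-3,4-disubstituted chroman-2-ols. The pyran ring is closed in a stepwise [4+2] sense, an intermolecular conjugate addition followed by a 6-exo-trig O-cyclization onto C2. C3 is controlled by the catalyst, whose diphenyl(silyloxy)methyl group shields the Si face of the enamine α-carbon so that C4 is taken up on the Re face (3R); C4 is controlled by the endo (synclinal) approach with the enamine nitrogen over the quinone methide oxygen, which places the two aryl groups trans (4S), and C2 is an uncontrolled hemiacetal centre that step 10 removes. The step needs regioselectivity (C3 to C4 and O1 to C2, fixed by the polarity of the two partners), site selectivity among the phenolic oxygens (the ring-A oxygen is the quinone methide oxygen, the 5''-OH stays locked in its hydrogen bond to the C4'' ketone and O7'' is benzylated) and chemoselectivity for the aldehyde over the hindered flavanone ketone, which should not condense with the bulky amine, so C2'' stays untouched.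

Step 10
Reactants: 15 (2S)-7-(benzyloxy)-6-{(3R,4S)-7-(benzyloxy)-3-[3-(benzyloxy)-2,4-dimethoxyphenyl]-2-hydroxychroman-4-yl}-2-[4-(benzyloxy)phenyl]-5-hydroxychroman-4-one
Product: 16 (2S)-7-(benzyloxy)-6-{(3R,4S)-7-(benzyloxy)-3-[3-(benzyloxy)-2,4-dimethoxyphenyl]chroman-4-yl}-2-[4-(benzyloxy)phenyl]-5-hydroxychroman-4-one
Conditions: Et3SiH (5 equiv), CF3CO2H (10 equiv), CH2Cl2, −20 to 0 °C
Reagents that add atoms: none
Why: Ionic hydrogenation of the lactol (ionization to the cyclic oxocarbenium ion, hydride transfer from silicon) should turn C2 into CH2 without opening the ring or touching C3 and C4, while the chelated, doubly ortho-oxygenated C4'' ketone is too poor an electrophile to be reduced at this temperature.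

Step 11
Reactants: 16 (2S)-7-(benzyloxy)-6-{(3R,4S)-7-(benzyloxy)-3-[3-(benzyloxy)-2,4-dimethoxyphenyl]chroman-4-yl}-2-[4-(benzyloxy)phenyl]-5-hydroxychroman-4-one
Product: 17 (2S)-5,7-dihydroxy-6-[(3R,4S)-7-hydroxy-3-(3-hydroxy-2,4-dimethoxyphenyl)chroman-4-yl]-2-(4-hydroxyphenyl)chroman-4-one (CNP0267463.1)
Conditions: H2 (1 atm), Pd/C (10 wt% Pd on carbon), EtOAc–MeOH, rt
Reagents that add atoms: none
Why: Catalytic hydrogenolysis should cleave the four aryl benzyl ethers under neutral conditions that leave the methyl ethers, the flavanone ketone, the C2''–O bond and all three stereocentres unchanged.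

**Compound list**

1 | (2S)-naringenin | O=C1C[C@@H](c2ccc(O)cc2)Oc2cc(O)cc(O)c12 | starting material
2 | (2S)-7-(benzyloxy)-2-[4-(benzyloxy)phenyl]-5-hydroxychroman-4-one | O=C1C[C@@H](c2ccc(OCc3ccccc3)cc2)Oc2cc(OCc3ccccc3)cc(O)c12 | intermediate
3 | (2S)-7-(benzyloxy)-2-[4-(benzyloxy)phenyl]-5-hydroxy-6-iodochroman-4-one | O=C1C[C@@H](c2ccc(OCc3ccccc3)cc2)Oc2cc(OCc3ccccc3)c(I)c(O)c12 | intermediate
4 | (2S)-7-(benzyloxy)-2-[4-(benzyloxy)phenyl]-5-hydroxy-4-oxochromane-6-carbaldehyde | O=C1C[C@@H](c2ccc(OCc3ccccc3)cc2)Oc2cc(OCc3ccccc3)c(C=O)c(O)c12 | intermediate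
5 | 3-(benzyloxy)phenol | Oc1cccc(OCc2ccccc2)c1 | starting material
6 | phenylboronic acid | OB(O)c1ccccc1 | starting material
7 | 7-(benzyloxy)-4-{(2S)-7-(benzyloxy)-2-[4-(benzyloxy)phenyl]-5-hydroxy-4-oxochroman-6-yl}-2-phenyl-4H-1,3,2-benzodioxaborinine (both C4 epimers; formed in the flask, not isolated) | O=C1C[C@@H](c2ccc(OCc3ccccc3)cc2)Oc2cc(OCc3ccccc3)c(C3OB(c4ccccc4)Oc4cc(OCc5ccccc5)ccc43)c(O)c12 | intermediate
8 | (2S)-7-(benzyloxy)-6-{[4-(benzyloxy)-2-hydroxyphenyl](hydroxy)methyl}-2-[4-(benzyloxy)phenyl]-5-hydroxychroman-4-one (both carbinol epimers) | O=C1C[C@@H](c2ccc(OCc3ccccc3)cc2)Oc2cc(OCc3ccccc3)c(C(O)c3ccc(OCc4ccccc4)cc3O)c(O)c12 | intermediate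
9 | 2,6-dimethoxyphenol | COc1cccc(OC)c1O | starting material
10 | 2-(benzyloxy)-1,3-dimethoxybenzene | COc1cccc(OC)c1OCc1ccccc1 | intermediate
11 | 3-(benzyloxy)-2,4-dimethoxybenzaldehyde | COc1ccc(C=O)c(OC)c1OCc1ccccc1 | intermediate
12 | 2-(benzyloxy)-1,3-dimethoxy-4-(2-methoxyethenyl)benzene (E/Z mixture) | COC=Cc1ccc(OC)c(OCc2ccccc2)c1OC | intermediate
13 | [3-(benzyloxy)-2,4-dimethoxyphenyl]acetaldehyde | O=CCc1ccc(OC)c(OCc2ccccc2)c1OC | intermediate
14 | (2S)-7-(benzyloxy)-6-{[4-(benzyloxy)-6-oxocyclohexa-2,4-dien-1-ylidene]methyl}-2-[4-(benzyloxy)phenyl]-5-hydroxychroman-4-one (o-quinone methide; formed in the flask, not isolated) | O=C1C[C@@H](c2ccc(OCc3ccccc3)cc2)Oc2cc(OCc3ccccc3)c(C=C3C=CC(OCc4ccccc4)=CC3=O)c(O)c12 | intermediate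
15 | (2S)-7-(benzyloxy)-6-{(3R,4S)-7-(benzyloxy)-3-[3-(benzyloxy)-2,4-dimethoxyphenyl]-2-hydroxychroman-4-yl}-2-[4-(benzyloxy)phenyl]-5-hydroxychroman-4-one (anomeric mixture at C2) | COc1ccc([C@@H]2C(O)Oc3cc(OCc4ccccc4)ccc3[C@H]2c2c(OCc3ccccc3)cc3c(c2O)C(=O)C[C@@H](c2ccc(OCc4ccccc4)cc2)O3)c(OC)c1OCc1ccccc1 | intermediate
16 | (2S)-7-(benzyloxy)-6-{(3R,4S)-7-(benzyloxy)-3-[3-(benzyloxy)-2,4-dimethoxyphenyl]chroman-4-yl}-2-[4-(benzyloxy)phenyl]-5-hydroxychroman-4-one | COc1ccc([C@@H]2COc3cc(OCc4ccccc4)ccc3[C@H]2c2c(OCc3ccccc3)cc3c(c2O)C(=O)C[C@@H](c2ccc(OCc4ccccc4)cc2)O3)c(OC)c1OCc1ccccc1 | intermediate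
17 | (2S)-5,7-dihydroxy-6-[(3R,4S)-7-hydroxy-3-(3-hydroxy-2,4-dimethoxyphenyl)chroman-4-yl]-2-(4-hydroxyphenyl)chroman-4-one (CNP0267463.1) | COc1ccc([C@@H]2COc3cc(O)ccc3[C@H]2c2c(O)cc3c(c2O)C(=O)C[C@@H](c2ccc(O)cc2)O3)c(OC)c1O | target

**Step count and risks**

Total step count: 11. Longest linear sequence: 7 steps (1, 2, 3, 4, 9, 10, 11 from (2S)-naringenin); the branch of steps 5–8 joins at step 9 and is equally 7 steps long to the target.

Steps most likely to fail:

1. Step 9. The arylacetaldehyde may self-condense faster than its enamine adds to the crowded methide carbon, which bears a doubly ortho-substituted aryl group. Facial control may be incomplete, or an exo approach followed by epimerization at C3 may erode the (3R,4S) sense. Fallback: the activation mode is changed from enamine catalysis to Brønsted-acid catalysis, setting out from 8 and from the (E)-isomer of enol ether 12 (step 8 is then not needed). With a chiral BINOL-derived phosphoric acid such as TRIP in toluene at low temperature, the ion-paired o-quinone methide 14 should undergo an inverse-electron-demand hetero-Diels–Alder reaction with the enol ether (methoxy group endo, aryl groups trans). This should give the acetal (2S)-7-(benzyloxy)-6-{(3R,4S)-7-(benzyloxy)-3-[3-(benzyloxy)-2,4-dimethoxyphenyl]-2-methoxychroman-4-yl}-2-[4-(benzyloxy)phenyl]-5-hydroxychroman-4-one F1. Because C2'' is fixed, the (3R,4S) and (3S,4R) trans adducts are diastereomers and should be separable by chromatography if the acid gives incomplete control. Et3SiH/CF3CO2H then reduces the acetal carbon and the route is rejoined at 16.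

2. Step 4. The chelated, doubly ortho-oxygenated aldehyde may be too weak an electrophile for the boronate-templated addition. The very easily ionized product may also be arylated a second time to a triarylmethane, or decompose on isolation. Fallback: the bond made is changed from C4–C4a to C4–C6'', setting out from iodide 3 (step 3 is then not needed). Commercial 4-(benzyloxy)-2-hydroxybenzaldehyde is silylated (TBSCl, imidazole, DMF) to 4-(benzyloxy)-2-[(tert-butyldimethylsilyl)oxy]benzaldehyde F2. A Nozaki–Hiyama–Kishi coupling of 3 with F2 (CrCl2, catalytic NiCl2, DMF, rt), whose organochromium reagent adds to aldehydes but not to the flavanone ketone, should give (2S)-7-(benzyloxy)-6-{[4-(benzyloxy)-2-[(tert-butyldimethylsilyl)oxy]phenyl](hydroxy)methyl}-2-[4-(benzyloxy)phenyl]-5-hydroxychroman-4-one F3. Buffered fluoride (TBAF, AcOH, THF, 0 °C) removes the silyl group and the route is rejoined at 8.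

3. Step 10. The oxocarbenium ion at C2 may lose the C3 proton to give the 4H-chromene enol ether, and reprotonation would scramble C3. The acid may also ionize the doubly benzylic C4, or the silane may reduce the ketone. Fallback: hydride transfer to a cation is replaced by a radical reduction, setting out from 15. Thiophenol with a catalytic amount of camphorsulfonic acid and MgSO4 in CH2Cl2 at 0 °C should trap the lactol as the O,S-acetal (2S)-7-(benzyloxy)-6-{(3R,4S)-7-(benzyloxy)-3-[3-(benzyloxy)-2,4-dimethoxyphenyl]-2-(phenylsulfanyl)chroman-4-yl}-2-[4-(benzyloxy)phenyl]-5-hydroxychroman-4-one F4. Bu3SnH with AIBN in toluene at 90 °C then cleaves the C–S bond through the C2 α-oxyalkyl radical, which takes a hydrogen atom from tin without touching C3, and the route is rejoined at 16.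

**Further compounds**

F1 | step 9 | (2S)-7-(benzyloxy)-6-{(3R,4S)-7-(benzyloxy)-3-[3-(benzyloxy)-2,4-dimethoxyphenyl]-2-methoxychroman-4-yl}-2-[4-(benzyloxy)phenyl]-5-hydroxychroman-4-one | COc1ccc([C@@H]2C(OC)Oc3cc(OCc4ccccc4)ccc3[C@H]2c2c(OCc3ccccc3)cc3c(c2O)C(=O)C[C@@H](c2ccc(OCc4ccccc4)cc2)O3)c(OC)c1OCc1ccccc1
F2 | step 4 | 4-(benzyloxy)-2-[(tert-butyldimethylsilyl)oxy]benzaldehyde | O=Cc1ccc(OCc2ccccc2)cc1O[Si](C)(C)C(C)(C)C
F3 | step 4 | (2S)-7-(benzyloxy)-6-{[4-(benzyloxy)-2-[(tert-butyldimethylsilyl)oxy]phenyl](hydroxy)methyl}-2-[4-(benzyloxy)phenyl]-5-hydroxychroman-4-one | O=C1C[C@@H](c2ccc(OCc3ccccc3)cc2)Oc2cc(OCc3ccccc3)c(C(O)c3ccc(OCc4ccccc4)cc3O[Si](C)(C)C(C)(C)C)c(O)c12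
F4 | step 10 | (2S)-7-(benzyloxy)-6-{(3R,4S)-7-(benzyloxy)-3-[3-(benzyloxy)-2,4-dimethoxyphenyl]-2-(phenylsulfanyl)chroman-4-yl}-2-[4-(benzyloxy)phenyl]-5-hydroxychroman-4-one | COc1ccc([C@@H]2C(Sc5ccccc5)Oc3cc(OCc4ccccc4)ccc3[C@H]2c2c(OCc3ccccc3)cc3c(c2O)C(=O)C[C@@H](c2ccc(OCc4ccccc4)cc2)O3)c(OC)c1OCc1ccccc1
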